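Millimolar per second is the unit I work in here: the substrate in this flask has several ways out, and I want them side by side at one moment.

substrate 0.50 mM; gas phase 0.044 mM (held); time 25 s

    gas phase ⇌ dissolved gas, rate k1*(csat - [dissolved gas]) (k1 = 46 /s, csat = 0.044 mM)
    dissolved gas + target → over-reacted product (k2 = 1100 /M/s)
    2 substrate → self-condensation product (k3 = 270 /M/s)
    crystals ⇌ target, rate k4*(cs4 - [target]) while solid is left; crystals form when [target] > cs4 (cs4 = 0.013 mM, k4 = 0.82 /s)
    substrate + dissolved gas ⇌ target (K5 = 15000 /M, k5 = 52000 /M/s)

- in percentages every species weighs as the substrate in it: one self-condensation product counts as two
- for target the crystals are counted in
- a step written with two of one species runs at k times the square of its concentration and takes two of it each time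
- as a solid, counted per litre of solution: crystals
- at the start none of the gas is dissolved
- run time (flask): 25 s

* amount of target and crystals together at 25 s, in percent of the substrate charged
* concentration of dissolved gas in solution at 25 s, in percent of saturation

At the charge, self-condensation takes 0.135 mM/s, while binding of substrate to dissolved gas starts from zero, with no gas dissolved yet. The ceiling of binding, saturated gas on substrate as charged, is 1.14 mM/s, higher than self-condensation, so the loss looks small at first sight. But binding runs back, and at saturation its balance holds dissolved target at

equilibrium constant × saturation = 0.660 times the free substrate.

Target in solution is therefore no exit. Substrate and dissolved target form one pool, a pre-equilibrium, reached in about 0.174 s, which is short against the run. Can the gas keep up? At balance free substrate stands at 0.301 mM, so the pool binds 0.199 mM in that time, which asks for 1.14 mM/s. The held gas phase delivers up to 2.02 mM/s into an empty solution, more than that, so after the first moments I take the solution as saturated.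

With free substrate at 0.301 mM, the two exits compare thus:

crystals: 0.152 mM/s
self-condensation: 0.0490 mM/s

The loss share, the part of what leaves the pool that goes to self-condensation, is 24.3%.

That holds for one moment, though. At 0.151 mM of free substrate the share drifts down to 14.7%. Against that, the time before balance costs about 4.69% of the charge. I commit to a loss of

burst + mean share = 24.2%.

Two smaller items remain. Free substrate stands at about 3.94% of the charge when target in solution meets its solubility. Target over-reacts at 0.0484 /s; its excess drains in about 3.07 s, then it sits at solubility, which costs 8.66%. So I expect 63.2% as target and crystals. Over-reaction at solubility leaves the gas short by 0.0311%, so I expect dissolved gas at >99.9%.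

The forecast gives 70% and 99.9%, higher than my yield, reasoning that “the charge therefore ends up as crystals”.

The flask gives 68.7% and >99.9%. Self-condensation product there stands at 20.7% after 25.0 s, less than my loss of 24.2%. The neighbouring flask, charged with 0.85 mM of substrate, starts its pool at 0.512 mM of free substrate, and there the loss share is 34.7%, higher than the 24.3% of the first flask. That neighbour ends with 30.1% as self-condensation product and 62.5% as target and crystals.

The constants are invented; the run is a simulation.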